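**Retrosynthetic overview**

1. The O8' ester is cut last, giving an allyl-protected (S)-hydroxymethylglutaric half ester (from (R)-mevalonolactone) and an 8'-hydroxy dienoate whose C4' ketone is held as a dioxolane, so that a free C8' alcohol never meets the enone.
2. The (2Z,4E) chain is cut at C4–C5: senecioic acid dianion plus a C5 lactol, by way of a dihydropyranone that is opened by E1cB.
3. Feature used: on ring A the chain carbon C5 (on the carbinol C1') and the oxymethylene C8' (on the quaternary C6') are cis, so C5–O–C8'–C6'–C1' can be a γ-lactone, i.e. a butenolide whose alkene is C1'=C6'.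
4. Ring A is cut at C1'–C2' and C5'–C6': Diels–Alder of that butenolide with the C2'–C5' 2-siloxydiene, the menthyl acetal at C8' choosing the face; the C1' hydroxyl is added afterwards through the dienolate.
5. Ring order: lactone ring (present from step 1), then ring A (step 3); the dioxolane and the dihydropyranone are temporary rings.

Key step: step 3

Assumption: (−)-menthol is the (1R,2S,5R) enantiomer and the two C5 epimers of its acetal with 1 are taken to be separable by crystallisation or chromatography; abscisic-acid locants are used (ring A C1'–C6', C7' the methyl on C2', C8' the oxymethylene and C9' the methyl on C6', chain C1–C5 with the C6 methyl on C3).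

**Route**

Step 1
Reactants: 1 5-hydroxy-4-methylfuran-2(5H)-one; 2 (−)-menthol
Product: 3 (5R)-5-[(1R,2S,5R)-menthyloxy]-4-methylfuran-2(5H)-one
Conditions: TsOH·H2O (cat.), PhMe, reflux, Dean–Stark; crystallisation (hexane, −20 °C); mother liquor re-equilibrated with TsOH
Reagents that add atoms: none
Why: Acid-catalysed acetalisation of the pseudo-acid with azeotropic removal of water should give both C5 epimers, which interconvert under the acidic conditions, so the (5R) epimer can be drawn out by crystallisation and the remainder recycled.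

Step 2
Reactants: 4 (E)-pent-3-en-2-one
Product: 5 (E)-tert-butyldimethyl(penta-1,3-dien-2-yloxy)silane
Conditions: TBSOTf (1.1 equiv), Et3N (1.5 equiv), Et2O, 0 °C
Reagents that add atoms: tert-butyldimethylsilyl trifluoromethanesulfonate, CC(C)(C)[Si](C)(C)OS(=O)(=O)C(F)(F)F
Why: Soft enolisation (silyl triflate activation of the carbonyl, amine deprotonation of the methyl group) should give the cross-conjugated 2-siloxydiene with the (E) alkene untouched.

Step 3
Reactants: 3 (5R)-5-menthyloxy-4-methylfuran-2(5H)-one; 5 (E)-2-(tert-butyldimethylsilyloxy)penta-1,3-diene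
Product: 6 cis-fused adduct (3R,3aR,7S,7aS)-5-(tert-butyldimethylsilyloxy)-3-[(1R,2S,5R)-menthyloxy]-3a,7-dimethyl-3a,4,7,7a-tetrahydro-2-benzofuran-1(3H)-one (C8' R, C6' R, C2' S, C1' S in abscisic-acid locants)
Conditions: 5 (4 equiv), BHT (cat.), PhMe, 130 °C, sealed tube (CH2Cl2, 12 kbar, 40 °C if conversion stalls)
Reagents that add atoms: none
Why: This is a normal-demand Diels–Alder reaction, concerted but asynchronous, of the kind known for 5-(menthyloxy)furan-2(5H)-ones with siloxydienes. Ring A closes by suprafacial union of the diene termini C2' and C5' with the butenolide alkene C1'=C6', forming C1'–C2' and C5'–C6', so the fusion to the lactone is necessarily cis. The quaternary centre C6' is set by the menthyloxy group on C8', which blocks its own face so that the diene adds anti to it; C1' follows from the cis addition, and C2' from the endo placing of the lactone carbonyl (this centre is erased in step 4). The step needs regiocontrol, and the diene supplies it: the 2-siloxy group and the terminal methyl both put the largest HOMO coefficient on the CH2 terminus, which bonds to the β-carbon C6'. The β-methyl group slows the dienophile, hence excess diene with heat or pressure.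

Step 4
Reactants: 6 Diels–Alder adduct (silyl enol ether)
Product: 7 (3R,3aR,7aS)-3-(menthyloxy)-3a,7-dimethyl-3a,4-dihydro-2-benzofuran-1,5(3H,7aH)-dione (C2'=C3' enone, C1'–H)
Conditions: Pd(OAc)2 (1.1 equiv), MeCN, 40 °C
Reagents that add atoms: none
Why: Saegusa oxidation: divalent palladium attacks the silyl enol ether at C3' and β-hydride elimination of the only available β-hydrogen (on C2') places the alkene at C2'=C3', which also erases the C2' stereocentre.

Step 5
Reactants: 7 enone lactone
Product: 9 (3R,3aR,7aR)-7a-hydroxy-3-(menthyloxy)-3a,7-dimethyl-3a,4-dihydro-2-benzofuran-1,5(3H,7aH)-dione (C1'–OH cis to the C9' methyl), via hydroperoxide 8 (not isolated)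
Conditions: O2 (1 atm), Cs2CO3 (0.3 equiv), P(OEt)3 (2 equiv), DMSO, 20 °C
Reagents that add atoms: dioxygen, O=O
Why: Base-mediated aerobic hydroxylation: the C1' hydrogen is γ to the enone and α to the lactone carbonyl, so carbonate should form the extended dienolate, which takes up O2 at the doubly activated tertiary carbon C1' and is reduced in situ by the phosphite; oxygen should arrive on the face of the C9' methyl because only that approach keeps the lactone cis-fused, which sets C1'.

Step 6
Reactants: 9 hydroxy enone lactone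
Product: 10 C4' 1,3-dioxolane of 9
Conditions: (TMSOCH2)2 (3 equiv), TMSOTf (0.1 equiv), CH2Cl2, −78 to −20 °C; pyridine quench
Reagents that add atoms: 1,2-bis(trimethylsilyloxy)ethane, C[Si](C)(C)OCCO[Si](C)(C)C
Why: Aprotic silyl-triflate-catalysed ketalisation (Noyori conditions) should protect the enone carbonyl without moving the C2'=C3' alkene and without touching the acylal-type C8' acetal; any silyl ether formed at O1' is lost in the alkaline medium of step 7.

Step 7
Reactants: 10 dioxolane menthyloxy lactone
Product: 13 (3aS,7aR) γ-lactone with C8' as CH2 (C5 carbonyl, O8' ring oxygen, C1'–OH, C4' dioxolane), via sodium formyl carboxylate 11 (not isolated), via sodium hydroxymethyl carboxylate 12 (not isolated)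
Conditions: NaBH4 (4 equiv), 0.5 M NaOH aq., THF, 0 to 20 °C; then 10% aq. citric acid to pH 4, 0 °C
Reagents that add atoms: sodium hydroxide, [Na+].[OH-]
Why: Saponification of the γ-alkoxy lactone (a pseudo-ester) gives the carboxylate and a hemiacetal that collapses to the C8' aldehyde with loss of menthol; borohydride should reduce the aldehyde as it forms and the γ-hydroxy acid relactonises on mild acidification, with no stereocentre touched and the dioxolane stable to the medium.

Step 8
Reactants: 13 dioxolane lactone
Product: 14 C5 lactol (both anomers)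
Conditions: iBu2AlH (2.5 equiv), CH2Cl2, −78 °C; aq. potassium sodium tartrate
Reagents that add atoms: none
Why: Partial reduction of a lactone with diisobutylaluminium hydride stops at the aluminium hemiacetal at −78 °C (one equivalent is spent on the tertiary hydroxyl), bringing C5 to the aldehyde level.

Step 9
Reactants: 14 lactol; 15 3-methylbut-2-enoic acid
Product: 18 6-substituted 4-methyl-5,6-dihydro-2H-pyran-2-one (ring A substituent with free C1' and C8' hydroxyls; C5 epimers), via dilithium dienediolate 16 (not isolated), via δ-hydroxy acid 17 (not isolated)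
Conditions: 15 (4 equiv), LiN(iPr)2 (8 equiv), THF, −78 to 0 °C; then 14, −78 to 20 °C; aq. NH4Cl, citric acid to pH 4; PhMe, 40 °C
Reagents that add atoms: none
Why: Vinylogous aldol addition of the senecioate dianion through its γ-carbon (favoured on warming) to the aldehyde form of the lactol alkoxide, followed by closure of the (2Z)-δ-hydroxy acid to the dihydropyranone, which locks the later C2=C3 geometry; the new C5 carbinol centre is removed in step 10.

Step 10
Reactants: 18 dihydropyranone
Product: 19 (2Z,4E)-5-[(1R,6S)-4,4-ethylenedioxy-1-hydroxy-6-(hydroxymethyl)-2,6-dimethylcyclohex-2-en-1-yl]-3-methylpenta-2,4-dienoic acid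
Conditions: KOtBu (4 equiv), THF, 0 to 20 °C; aq. citric acid to pH 4
Reagents that add atoms: none
Why: E1cB ring opening: deprotonation at C4 expels the carboxylate from C5, so the C4=C5 alkene should form trans to the bulky C1' group while C2=C3 keeps the cis geometry it had in the ring, giving (2Z,4E).

Step 11
Reactants: 19 dienoic acid
Product: 20 allyl ester of 19
Conditions: allyl bromide (1.5 equiv), KHCO3 (2 equiv), DMF, 20 °C, dark
Reagents that add atoms: allyl bromide, C=CCBr
Why: SN2 O-alkylation of the carboxylate; the primary and tertiary hydroxyls are not alkylated by bicarbonate.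

Step 12
Reactants: 21 (R)-mevalonolactone
Product: 23 4-methoxybenzyl (3R)-3,5-dihydroxy-3-methylpentanoate, via potassium mevalonate 22 (not isolated)
Conditions: KOH (1.0 equiv), H2O/MeOH, 20 °C, evaporate; then 4-methoxybenzyl chloride (1.1 equiv), Bu4NI (cat.), DMF, 20 °C
Reagents that add atoms: potassium hydroxide, [K+].[OH-]; 4-methoxybenzyl chloride, COc1ccc(CCl)cc1
Why: Saponification of the δ-lactone and SN2 alkylation of the carboxylate mask the C1 carboxyl while freeing the C5 alcohol; the stereocentre is not involved.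

Step 13
Reactants: 23 4-methoxybenzyl mevalonate
Product: 25 (3R)-3-hydroxy-5-[(4-methoxybenzyl)oxy]-3-methyl-5-oxopentanoic acid, via aldehyde 24 (not isolated)
Conditions: TEMPO (0.2 equiv), PhI(OAc)2 (2.5 equiv), MeCN/H2O (1:1), 20 °C
Reagents that add atoms: water, O
Why: Nitroxyl-catalysed oxidation of the primary alcohol through the aldehyde hydrate to the acid; the tertiary alcohol cannot be oxidised and the benzylic ester tolerates the oxidant.

Step 14
Reactants: 25 half ester
Product: 26 1-(4-methoxybenzyl) 5-allyl (3R)-3-hydroxy-3-methylpentanedioate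
Conditions: allyl bromide (1.5 equiv), KHCO3 (2 equiv), DMF, 20 °C
Reagents that add atoms: allyl bromide, C=CCBr
Why: SN2 O-alkylation of the carboxylate differentiates the two arms of the glutarate.

Step 15
Reactants: 26 mixed diester
Product: 27 (3S)-5-(allyloxy)-3-hydroxy-3-methyl-5-oxopentanoic acid
Conditions: TFA, anisole (5 equiv), CH2Cl2, 0 °C
Reagents that add atoms: none
Why: Acidolysis of the 4-methoxybenzyl ester through the stabilised benzylic cation, which anisole traps (Friedel–Crafts alkylation); the allyl ester and the tertiary alcohol, flanked by two electron-poor methylenes, should survive.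

Step 16
Reactants: 20 allyl dienoate with free C8' alcohol; 27 allyl half ester acid
Product: 28 fully protected ester (O8' acylated, both carboxyls as allyl esters, C4' dioxolane)
Conditions: 27 (1.5 equiv), EDC·HCl (2 equiv), DMAP (0.5 equiv), CH2Cl2, 0 to 20 °C, dark
Reagents that add atoms: none
Why: Steglich esterification; only the primary C8' hydroxyl should be acylated because the C1' and glutarate hydroxyls are tertiary, and the glutarate stereocentre is not touched.

Step 17
Reactants: 28 protected ester
Product: 30 target CNP0183058.1, via diacid dioxolane 29 (not isolated)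
Conditions: Pd(PPh3)4 (5 mol %), morpholine (6 equiv), THF, 20 °C, dark; then 1 M HCl aq., THF, 20 °C
Reagents that add atoms: water, O
Why: Tsuji–Trost deallylation (zerovalent palladium ionises both allyl esters and morpholine takes up the allyl groups) followed by acid hydrolysis of the dioxolane, which is safe at this point because O8' is acylated and cannot add to the enone.

**Compound list**

1 | 5-hydroxy-4-methylfuran-2(5H)-one | CC1=CC(=O)OC1O | starting material
2 | (−)-menthol, (1R,2S,5R) | CC(C)[C@@H]1CC[C@@H](C)C[C@H]1O | starting material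
3 | (5R)-5-[(1R,2S,5R)-menthyloxy]-4-methylfuran-2(5H)-one | CC1=CC(=O)O[C@H]1O[C@@H]2C[C@H](C)CC[C@H]2C(C)C | intermediate
4 | (E)-pent-3-en-2-one | C/C=C/C(C)=O | starting material
5 | (E)-tert-butyldimethyl(penta-1,3-dien-2-yloxy)silane | C=C(O[Si](C)(C)C(C)(C)C)/C=C/C | intermediate
6 | cis-fused endo adduct, (3R,3aR,7S,7aS) silyl enol ether menthyloxy lactone | C[C@H]1C=C(O[Si](C)(C)C(C)(C)C)C[C@]2(C)[C@H]1C(=O)O[C@H]2O[C@@H]3C[C@H](C)CC[C@H]3C(C)C | intermediate
7 | (3R,3aR,7aS) enone menthyloxy lactone (C1'–H) | CC1=CC(=O)C[C@]2(C)[C@H]1C(=O)O[C@H]2O[C@@H]3C[C@H](C)CC[C@H]3C(C)C | intermediate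
8 | C1' hydroperoxide of 7 (OOH cis to the C9' methyl) | CC1=CC(=O)C[C@]2(C)[C@@]1(OO)C(=O)O[C@H]2O[C@@H]3C[C@H](C)CC[C@H]3C(C)C | intermediate
9 | (3R,3aR,7aR) 1'-hydroxy enone menthyloxy lactone | CC1=CC(=O)C[C@]2(C)[C@@]1(O)C(=O)O[C@H]2O[C@@H]3C[C@H](C)CC[C@H]3C(C)C | intermediate
10 | C4' 1,3-dioxolane of 9 | CC1=CC2(OCCO2)C[C@]3(C)[C@@]1(O)C(=O)O[C@H]3O[C@@H]4C[C@H](C)CC[C@H]4C(C)C | intermediate
11 | sodium 1'-hydroxy-6'-formyl carboxylate (ring-opened, dioxolane) | CC1=CC2(OCCO2)C[C@@](C)(C=O)[C@@]1(O)C(=O)[O-].[Na+] | intermediate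
12 | sodium 1'-hydroxy-6'-(hydroxymethyl) carboxylate (dioxolane) | CC1=CC2(OCCO2)C[C@@](C)(CO)[C@@]1(O)C(=O)[O-].[Na+] | intermediate
13 | (3aS,7aR) 1'-hydroxy γ-lactone (C5 carbonyl, C8' CH2–O), C4' dioxolane | CC1=CC2(OCCO2)C[C@]3(C)[C@@]1(O)C(=O)OC3 | intermediate
14 | C5 lactol of 13 (anomer mixture) | CC1=CC2(OCCO2)C[C@]3(C)[C@@]1(O)C(O)OC3 | intermediate
15 | 3-methylbut-2-enoic acid (senecioic acid) | CC(C)=CC(=O)O | starting material
16 | dilithium 3-methylbuta-1,3-diene-1,1-diolate (senecioate dianion) | C=C(C)C=C([O-])[O-].[Li+].[Li+] | intermediate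
17 | (2Z)-5-hydroxy-3-methyl-5-(ring A)pent-2-enoic acid, C1' and C8' hydroxyls free, C5 epimers | CC1=CC2(OCCO2)C[C@@](C)(CO)[C@@]1(O)C(O)C/C(C)=C\C(=O)O | intermediate
18 | 4-methyl-6-(ring A)-5,6-dihydro-2H-pyran-2-one (C1'–OH, C8'–OH, dioxolane; C5 epimers) | CC1=CC2(OCCO2)C[C@@](C)(CO)[C@@]1(O)C3CC(C)=CC(=O)O3 | intermediate
19 | (2Z,4E)-5-[(1R,6S)-4,4-ethylenedioxy-1-hydroxy-6-(hydroxymethyl)-2,6-dimethylcyclohex-2-en-1-yl]-3-methylpenta-2,4-dienoic acid | CC1=CC2(OCCO2)C[C@@](C)(CO)[C@@]1(O)/C=C/C(C)=C\C(=O)O | intermediate
20 | allyl ester of 19 | CC1=CC2(OCCO2)C[C@@](C)(CO)[C@@]1(O)/C=C/C(C)=C\C(=O)OCC=C | intermediate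
21 | (R)-mevalonolactone | C[C@@]1(O)CCOC(=O)C1 | starting material
22 | potassium (R)-mevalonate | [K+].[O-]C(=O)C[C@](C)(O)CCO | intermediate
23 | 4-methoxybenzyl (3R)-3,5-dihydroxy-3-methylpentanoate | COc1ccc(COC(=O)C[C@](C)(O)CCO)cc1 | intermediate
24 | 4-methoxybenzyl 3-hydroxy-3-methyl-5-oxopentanoate (aldehyde) | COc1ccc(COC(=O)C[C@](C)(O)CC=O)cc1 | intermediate
25 | (3R)-3-hydroxy-5-[(4-methoxybenzyl)oxy]-3-methyl-5-oxopentanoic acid | COc1ccc(COC(=O)C[C@](C)(O)CC(=O)O)cc1 | intermediate
26 | 1-(4-methoxybenzyl) 5-allyl (3R)-3-hydroxy-3-methylpentanedioate | COc1ccc(COC(=O)C[C@](C)(O)CC(=O)OCC=C)cc1 | intermediate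
27 | (3S)-5-(allyloxy)-3-hydroxy-3-methyl-5-oxopentanoic acid | OC(=O)C[C@](C)(O)CC(=O)OCC=C | intermediate
28 | allyl (2Z,4E)-dienoate acylated at O8' by the allyl (3R)-hydroxymethylglutarate, C4' dioxolane | CC1=CC2(OCCO2)C[C@@](C)(COC(=O)C[C@](C)(O)CC(=O)OCC=C)[C@@]1(O)/C=C/C(C)=C\C(=O)OCC=C | intermediate
29 | diacid with C4' dioxolane | CC1=CC2(OCCO2)C[C@@](C)(COC(=O)C[C@](C)(O)CC(=O)O)[C@@]1(O)/C=C/C(C)=C\C(=O)O | intermediate
30 | (2Z,4E)-5-[(1R,6S)-6-({[(3R)-4-carboxy-3-hydroxy-3-methylbutanoyl]oxy}methyl)-1-hydroxy-2,6-dimethyl-4-oxocyclohex-2-en-1-yl]-3-methylpenta-2,4-dienoic acid | CC1=CC(=O)C[C@@](C)(COC(=O)C[C@](C)(O)CC(=O)O)[C@@]1(O)/C=C/C(C)=C\C(=O)O | target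

**Step count and risks**

Total step count: 17. Longest linear sequence: 12 steps (steps 1, 3 to 11, 16 and 17); the diene (step 2) and the glutarate fragment (steps 12 to 15) are side branches.

Steps most likely to fail:

- **Step 3.** The cycloaddition may stall, because the β-methyl group hinders bond formation at C6' and the siloxydiene desilylates or oligomerises on long heating. The fallback forms the same two bonds stepwise by an anionic double Michael addition and sets out from 3 and 4. LiN(iPr)2 (THF, −78 °C) deprotonates 4 at its methyl group to lithium (E)-penta-1,3-dien-2-olate F1, whose CH2 terminus adds to C6' of 3 anti to the menthyloxy group. The lactone enolate so formed closes onto the enone β-carbon C2' to give the lithium ketone enolate F2. TBSOTf silylates it to the silyl enol ether F3 (6 or its C2' epimer), and Saegusa oxidation as in step 4 brings the sequence back to the route at 7.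

- **Step 5.** Oxygen may be taken up at C3' of the dienolate instead of C1', or on the face that would give a trans-fused lactone, and the hydroperoxide may fragment before it is reduced. The fallback hydroxylates before the enone exists, so that C1' is the only acidic position, and sets out from 6. LiN(iPr)2 (THF, −78 °C) forms the lactone enolate while the silyl enol ether stays in place, and 2-(phenylsulfonyl)-3-phenyloxaziridine transfers oxygen to C1' to give the α-hydroxy lactone silyl enol ether F4. Saegusa oxidation of F4 (Pd(OAc)2, MeCN) gives 9, where the route is rejoined.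

- **Step 9.** The dianion may add slowly, or through its α-carbon, to a hindered aldehyde that exists only in equilibrium with the lactol alkoxide, and any (2E) adduct cannot lactonise. The fallback builds the diene by cross-coupling and sets out from 14. Dimethyl (1-diazo-2-oxopropyl)phosphonate with K2CO3 in MeOH converts the lactol into the 1'-ethynyl diol F5. Bu3SnH with PdCl2(PPh3)2 (cat.) in THF adds across the alkyne in syn fashion to give the (E)-vinylstannane F6. Stille coupling (PdCl2(MeCN)2, DMF, 20 °C) with (Z)-3-iodobut-2-enoic acid F7, made from but-2-ynoic acid with NaI in AcOH, should give the (2Z,4E)-acid 19 with retention at both alkenes, where the route is rejoined.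

Further compounds
F1 | step 3 | lithium (E)-penta-1,3-dien-2-olate | [Li+].C=C([O-])/C=C/C
F2 | step 3 | lithium enolate of the cis-fused bicyclic ketone (C3'=C4' enolate, C2' epimers) | [Li+].CC1C=C([O-])C[C@]2(C)[C@H]1C(=O)O[C@H]2O[C@@H]3C[C@H](C)CC[C@H]3C(C)C
F3 | step 3 | silyl enol ether, 6 or its C2' epimer | CC1C=C(O[Si](C)(C)C(C)(C)C)C[C@]2(C)[C@H]1C(=O)O[C@H]2O[C@@H]3C[C@H](C)CC[C@H]3C(C)C
F4 | step 5 | 1'-hydroxy derivative of 6 (α-hydroxy lactone, silyl enol ether kept) | C[C@H]1C=C(O[Si](C)(C)C(C)(C)C)C[C@]2(C)[C@@]1(O)C(=O)O[C@H]2O[C@@H]3C[C@H](C)CC[C@H]3C(C)C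
F5 | step 9 | 1'-ethynyl diol (C4' dioxolane) | CC1=CC2(OCCO2)C[C@@](C)(CO)[C@@]1(O)C#C
F6 | step 9 | (E)-2-(tributylstannyl)vinyl diol (C4' dioxolane) | CC1=CC2(OCCO2)C[C@@](C)(CO)[C@@]1(O)/C=C/[Sn](CCCC)(CCCC)CCCC
F7 | step 9 | (Z)-3-iodobut-2-enoic acid | C/C(I)=C/C(=O)O
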